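The ratio to watch is reagent molarity in delta over reagent molarity in zeta. Two chemists dispute it before either flask is run.

| flask | starting material | reagent | free catalyst | temperature | remark | time |
|---|---|---|---|---|---|---|
| elm | 0.14 M | 1.2 equiv | 5.6 mol% | 75 °C | run made earlier |  |
| birch | 0.42 M | 1.2 equiv | 5.6 mol% | 86 °C | run made earlier |  |
| cedar | 0.50 M | 1.4 equiv | 5.6 mol% | 75 °C | run made earlier |  |
| delta | 0.25 M | 2.40 equiv | 5.6 mol% | 80 °C |  | 6.0 min |
| zeta | 0.50 M | 1.20 equiv | 5.6 mol% | 80 °C |  | 6.0 min |

- elm (time / min: product / %, starting material / %): 0.667: 0, 100.2; 1.33: 0, 98.7; 2.00: 1.9, 97.9; 2.50: 1.2, 96.7; 3.00: 2.6, 96.3; 4.00: 3.6, 94.8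
- birch (time / min: product / %, starting material / %): 0.333: 0.6, 97.7; 0.500: 2.3, 97.3; 0.833: 3.6, 95.3; 1.33: 7.0, 90.2; 2.00: 10.2, 87.5; 3.00: 17.0, 81.4; 4.00: 21.9, 76.7
- cedar (time / min: product / %, starting material / %): 0.333: 0, 98.4; 0.667: 0.7, 97.2; 1.33: 2.7, 95.6; 2.00: 4.4, 92.2; 4.00: 11.1, 87.1

(scatter of a reading: 0.5 percentage points)

- amounts and yields of product count idle complex too
- the numbers in the tables scatter by 0.5 percentage points (one standard deviation)
- steps thought possible: reagent + free catalyst -> catalyst intermediate A; starting material + catalyst intermediate A -> catalyst intermediate B; catalyst intermediate B -> catalyst intermediate C; catalyst intermediate C -> free catalyst + product; catalyst intermediate A + product -> spent catalyst; free catalyst + product <-> idle complex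
- where the amount of starting material changes, what is given in equivalents or mol% on it follows

- which of the two ends with the higher amount of product, in percent of the starting material charged ("neither" if they lie within 2 percentage points) (delta / zeta / neither)
- product at the end, in percent of the starting material charged, delta
- product at the end, in percent of the starting material charged, zeta

Let c_R be reagent molarity, the starting-material molarity times the equivalents. Delta has 0.600 M and zeta 0.600 M, so the ratio ρ is 1.00. Delta has half of zeta's starting material, and that is where we part.

The first chemist reads the percent rate as following starting-material molarity. She expects delta to lag, and she holds that “extra equivalents help little”.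

I read it otherwise. The loading is fixed in mol%, so catalyst per starting material is equal in these flasks. Percent conversion then follows what each catalyst does. At 4.00 min cedar had lost more starting material than it had made product, so I take the entry of starting material as quick and expect the entry of reagent on free catalyst to count.

Elm and cedar share temperature and loading. At 4.00 min elm had lost 5.20% and cedar 12.9%, at reagent molarities of 0.168 M and 0.700 M. The reagent exponent n, the apparent order: the power of c_R that percent conversion follows at fixed time, temperature and loading, reads 0.637, with the scatter of the readings. I carry it to 80 °C. Then delta's conversion over zeta's is ρ to the n, or 1.00, so I say neither.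

Her forecast differs: zeta ahead, with delta at 14.5% and zeta at 23%.

The flasks give neither: delta 23.0%, zeta 23.1%.

    reagent + free catalyst → catalyst intermediate A (k = 2.50 M⁻¹ min⁻¹, Ea = 73.0 kJ mol⁻¹)
    starting material + catalyst intermediate A → catalyst intermediate B (k = 42.0 M⁻¹ min⁻¹, Ea = 59.0 kJ mol⁻¹)
    catalyst intermediate B → catalyst intermediate C (k = 4.30 min⁻¹, Ea = 85.0 kJ mol⁻¹)
    catalyst intermediate C → free catalyst + product (k = 3.40 min⁻¹, Ea = 105 kJ mol⁻¹)
    catalyst intermediate A + product → spent catalyst (k = 0.810 M⁻¹ min⁻¹, Ea = 87.0 kJ mol⁻¹)
    free catalyst + product ⇌ idle complex (K = 1.50 M⁻¹, k = 0.470 M⁻¹ min⁻¹, Ea = 74.0 kJ mol⁻¹, ΔH = −31.0 kJ mol⁻¹)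
    (constants at 80 °C)

Her zeta figure stands; delta is where she falls short. Take delta back to 1.20 equiv. Its c_R falls to half, and n then gives 14.8%. Delta simulated with the difference in equivalents taken away ends at 14.8%. So the extra equivalents lift delta by 8.1 percentage points, which is part of the answer. Both flasks stop where they do because the run is short: left until 60.0 min, delta gives 92.6% and zeta 90.4%.

Her view has its ground where equivalents stay put. A neighbour like zeta at 0.30 M has c_R lower by the ratio 0.600, and n gives conversion 18.1%. That flask converts 18.4% and ends at 16.8% product, below zeta.

The numbers in the tables are simulated for substances that don't exist; the scatter is artificial.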